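**Retrosynthetic overview**
1. The target is two copies of one homochiral trans-fused 2,2,5a-trimethylperhydro-1-benzoxepine joined tail to tail by CH2–CH2. The left copy is ring A (oxepanol) plus ring B (methylidenecyclohexane); the right copy is ring C (cyclohexane with the tertiary carbinol) plus ring D (oxepanone). Locants C2–C23 count along the squalene-like chain from the left gem-dimethyl carbon (C2) to the right one (C23).
2. Enabling feature: in the left bicycle the ether oxygen joins the gem-dimethyl carbon C2 to the ring-fusion CH (C7), the hydroxyl sits on C3 next to C2, the methyl-bearing ring-fusion carbon C6 is next to C7, and ring B carries its methylidene on C10 next to the side-chain CH (C11). This pattern is a (3S)-2,3-epoxide, a (6S,7S)-6,7-epoxide and a 10,11-alkene with a silylmethyl group on C10, so the O–C2 and C6–C11 bonds are cut together to an acyclic diepoxy Z-allylsilane.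
3. The central C12–C13 bond is cut to an α-sulfonyl carbanion on the right bicycle and the allylic chloride 11. The right bicycle comes from the same diepoxy allylsilane (as sulfone 12) by the same cascade, then ozonolysis and methyl addition.
4. Chloride 11 is made in six steps from geranyl bromide and methyl acetoacetate (dianion alkylation, Z-enol triflate, Shi epoxidation, Kumada coupling, reduction, chlorination) and is used twice.
5. Ring order: rings D and C in step 8 (D before C within the cascade); rings A and then B in step 14, ring B being the last ring of the skeleton to close.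

Key step: step 14

Remark: the L-fructose-derived enantiomer of the Shi ketone is assumed to be purchasable (it is otherwise prepared from L-sorbose).

**Step 1**
Reactants: 1 methyl acetoacetate; 2 geranyl bromide
Product: 4 methyl (6E)-7,11-dimethyl-3-oxododeca-6,10-dienoate, via sodium lithium dianion 3 (not isolated)
Conditions: NaH, THF, 0 °C; n-BuLi, 0 °C; then 2, 0 °C → rt; aq. HCl
Reagents that add atoms: none
Why: The 1,3-dianion of the β-keto ester alkylates only at its terminal carbon, and SN2 displacement of the primary allylic bromide keeps the E alkene (γ-alkylation of an acetoacetate dianion).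

**Step 2**
Reactants: 4 β-keto ester
Product: 6 methyl (2Z,6E)-7,11-dimethyl-3-(trifluoromethylsulfonyloxy)dodeca-2,6,10-trienoate, via lithium enolate 5 (not isolated)
Conditions: aq. LiOH (sat.), Tf2O, toluene, 5 °C
Reagents that add atoms: trifluoromethanesulfonic anhydride, O=S(=O)(OS(=O)(=O)C(F)(F)F)C(F)(F)F
Why: The lithium-chelated enolate of the β-keto ester is Z and is O-sulfonylated in the two-phase medium before it equilibrates, so triflate and ester end up cis (stereoselective enol triflate formation from an acyclic β-keto ester).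

**Step 3**
Reactants: 6 Z-enol triflate
Product: 7 methyl (2Z,6S,7S,10S)-6,7:10,11-diepoxy-7,11-dimethyl-3-(trifluoromethylsulfonyloxy)dodec-2-enoate
Conditions: L-fructose-derived Shi ketone (0.6 equiv), Oxone (2KHSO5·KHSO4·K2SO4), K2CO3, Bu4NHSO4, MeCN–dimethoxymethane–aq. Na2B4O7 buffer, pH 10.5, 0 °C
Reagents that add atoms: Oxone, active component potassium peroxymonosulfate, [K+].[O-]S(=O)(=O)OO
Why: The chiral dioxirane epoxidises the two electron-rich trisubstituted alkenes through the spiro transition state from the face that gives S at every epoxide carbon, while the alkene bearing ester and triflate is too electron-poor to react (Shi epoxidation, catalyst control).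

**Step 4**
Reactants: 7 diepoxy enol triflate
Product: 8 methyl (2Z,6S,7S,10S)-6,7:10,11-diepoxy-7,11-dimethyl-3-[(trimethylsilyl)methyl]dodec-2-enoate
Conditions: Pd(PPh3)4 (5 mol%), Me3SiCH2MgCl, Et2O–THF, 0 °C
Reagents that add atoms: (trimethylsilyl)methylmagnesium chloride, C[Si](C)(C)C[Mg]Cl
Why: Zerovalent palladium inserts into the activated vinyl C–OTf bond and couples with the poorly nucleophilic silylmethyl Grignard reagent with retention of alkene geometry, which should be faster than attack of this reagent on the ester or the trisubstituted epoxides (Kumada coupling).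

**Step 5**
Reactants: 8 diepoxy allylsilane ester
Product: 9 (2Z,6S,7S,10S)-6,7:10,11-diepoxy-7,11-dimethyl-3-[(trimethylsilyl)methyl]dodec-2-en-1-ol
Conditions: i-Bu2AlH (2.5 equiv), CH2Cl2, −78 °C; aq. potassium sodium tartrate (KNaC4H4O6)
Reagents that add atoms: none
Why: The aluminium hydride reduces the conjugated ester in a 1,2 sense at −78 °C, where trisubstituted epoxides and the allylsilane are inert, and the non-acidic work-up avoids acid-induced 1,4-loss of silanol (ester reduction).

**Step 6**
Reactants: 9 allylic alcohol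
Product: 11 (2Z,6S,7S,10S)-1-chloro-6,7:10,11-diepoxy-7,11-dimethyl-3-[(trimethylsilyl)methyl]dodec-2-ene, via allylic mesylate 10 (not isolated)
Conditions: MsCl, s-collidine, LiCl, DMF, 0 °C; used without storage
Reagents that add atoms: lithium chloride, [Li+].[Cl-]
Why: The mesylate formed in situ is displaced by chloride in an SN2 reaction under buffered, non-ionising conditions, which keeps the Z alkene and avoids ionisation to the silicon-stabilised allyl cation (alcohol to allylic chloride through the mesylate).

**Step 7**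
Reactants: 11 allylic chloride
Product: 12 [(2Z,6S,7S,10S)-6,7:10,11-diepoxy-7,11-dimethyl-3-[(trimethylsilyl)methyl]dodec-2-en-1-yl] phenyl sulfone
Conditions: PhSO2Na, DMF, 0 °C → rt
Reagents that add atoms: sodium benzenesulfinate, [Na+].[O-]S(=O)c1ccccc1
Why: The sulfinate is S-alkylated by the primary allylic chloride in a dipolar aprotic solvent without allylic transposition (SN2 sulfinate alkylation).

**Step 8**
Reactants: 12 diepoxy allylsilane sulfone
Product: 14 (3S,5aS,6R,9aS)-2,2,5a-trimethyl-7-methylidene-6-[(phenylsulfonyl)methyl]decahydro-1-benzoxepin-3-ol, via silyl ether 13 (not isolated)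
Conditions: Me3SiOTf (0.5 equiv), 2,6-di-tert-butyl-4-methylpyridine, CH2Cl2, −78 °C; then K2CO3 (cat.), MeOH, rt
Reagents that add atoms: none
Why: The silyl triflate activates the terminal epoxide, the neighbouring epoxide oxygen opens it at the tertiary carbon to a bicyclic epoxonium ion, and the Z-allylsilane closes the cyclohexane at the tertiary epoxonium carbon through a chair with loss of silicon, so the trans ring fusion follows from anti opening of the (S,S)-epoxide and the equatorial sulfonylmethyl group from the Z alkene (Lewis acid tandem oxa-/carbacyclisation of a 1,5-diepoxide with allylsilane termination).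

**Step 9**
Reactants: 14 bicyclic methylidene sulfone
Product: 16 (3S,5aS,6S,9aS)-3-hydroxy-2,2,5a-trimethyl-6-[(phenylsulfonyl)methyl]octahydro-1-benzoxepin-7(2H)-one, via spiro ozonide 15 (not isolated)
Conditions: O3, CH2Cl2, −78 °C; then Me2S, −78 °C → rt
Reagents that add atoms: ozone, [O-][O+]=O
Why: The 1,1-disubstituted alkene is the only C=C bond and is cleaved through the ozonide to the cyclohexanone under a neutral reductive work-up that leaves the base-sensitive β-sulfonyl ketone and its equatorial α-substituent untouched (ozonolysis).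

**Step 10**
Reactants: 16 keto sulfone
Product: 17 (3S,5aS,6S,7R,9aS)-2,2,5a,7-tetramethyl-6-[(phenylsulfonyl)methyl]decahydro-1-benzoxepine-3,7-diol
Conditions: MeLi, CeCl3 (anhydrous), THF, −78 °C; aq. NH4Cl
Reagents that add atoms: methyllithium, [Li]C
Why: The weakly basic organocerium reagent adds to the hindered ketone without enolisation (which would expel sulfinate), and it attacks along the equatorial trajectory, away from the axial angular methyl that is 1,3-diaxial to an axial approach, so the new carbinol has axial hydroxyl and equatorial methyl (organocerium 1,2-addition, substrate control).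

**Step 11**
Reactants: 17 diol sulfone; 11 allylic chloride
Product: 19 (3S,5aS,6S,7R,9aS)-6-[(3Z,7S,8S,11S)-7,8:11,12-diepoxy-8,12-dimethyl-1-(phenylsulfonyl)-4-[(trimethylsilyl)methyl]tridec-3-en-1-yl]-2,2,5a,7-tetramethyldecahydro-1-benzoxepine-3,7-diol (both epimers at the sulfonyl carbon), via trilithio sulfone 18 (not isolated)
Conditions: n-BuLi (3.3 equiv), THF–DMPU, −78 °C; then 11, −78 → −30 °C; aq. NH4Cl
Reagents that add atoms: none
Why: After both hydroxyls are deprotonated, the third equivalent of base gives the α-sulfonyl carbanion, the most nucleophilic site, which displaces the primary allylic chloride in an SN2 reaction without touching the epoxides; the uncontrolled sulfonyl-bearing centre is removed in step 12 (α-sulfonyl carbanion alkylation).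

**Step 12**
Reactants: 19 coupled sulfone
Product: 20 (3S,5aS,6S,7R,9aS)-6-[(3Z,7S,8S,11S)-7,8:11,12-diepoxy-8,12-dimethyl-4-[(trimethylsilyl)methyl]tridec-3-en-1-yl]-2,2,5a,7-tetramethyldecahydro-1-benzoxepine-3,7-diol
Conditions: Na(Hg) (6% Na), MeOH–THF, −20 °C
Reagents that add atoms: none
Why: Electron transfer from sodium amalgam cleaves the C–S bond and methanol protonates the carbanion, while epoxides, allylsilane and free hydroxyls are inert to this reductant (reductive desulfonylation).

**Step 13**
Reactants: 20 seco-diol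
Product: 21 (5aS,6S,7R,9aS)-6-[(3Z,7S,8S,11S)-7,8:11,12-diepoxy-8,12-dimethyl-4-[(trimethylsilyl)methyl]tridec-3-en-1-yl]-7-hydroxy-2,2,5a,7-tetramethyloctahydro-1-benzoxepin-3(2H)-one
Conditions: Pr4N[RuO4] (5 mol%), N-methylmorpholine N-oxide, 4 Å molecular sieves, CH2Cl2, rt
Reagents that add atoms: none
Why: The perruthenate oxidises the only secondary alcohol under neutral conditions, the tertiary alcohol cannot be oxidised, and epoxides and allylsilane tolerate the reagent (Ley–Griffith oxidation).

**Step 14**
Reactants: 21 seco-ketone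
Product: 23 target CNP0160418.1, via bis(trimethylsilyl) ether 22 (not isolated)
Conditions: Me3SiOTf (2.5 equiv), 2,6-di-tert-butyl-4-methylpyridine (3 equiv), CH2Cl2 (0.005 M), −78 °C; then K2CO3, MeOH, rt
Reagents that add atoms: none
Why: Me3SiOTf silylates the terminal C2–C3 epoxide, whose tertiary carbon C2 is attacked by the oxygen of the C6–C7 epoxide to give a bicyclic epoxonium ion; C11 of the Z-allylsilane then opens this ion at tertiary C6 with inversion, and the β-silyl cation at C10 loses Me3Si+ (which returns Me3SiOTf) to leave only the exocyclic methylidene. The closest known reaction type is the silyl-triflate-promoted tandem oxa-/carbacyclisation of 1,5-diepoxides terminated by carbon π-nucleophiles, combined with the epoxide–allylsilane cyclisation that delivers exocyclic alkenes. Ring A closes in a net 7-endo mode (endo attack of the epoxide oxygen at C2 to a 7-oxoniabicyclo[4.1.0]heptane, which becomes the oxepane when the C6–O bond breaks), and ring B closes last in a 6-endo mode at both the epoxonium carbon and the alkene, through a chair transition state. C3 and C7 keep their epoxide C–O bonds and configurations, the quaternary C6 is set by stereospecific backside opening of the (6S,7S)-epoxide (trans ring fusion, axial methyl), and C11 is set by the chair together with the Z alkene geometry, which places the side chain equatorial and its hydrogen cis to the C7 hydrogen. The step needs endo (tertiary-carbon) regioselectivity at both epoxides over 5-exo tetrahydrofuran formation, which the methyl substitution of the trisubstituted epoxides and the non-nucleophilic medium should secure, and a single terminating regiochemistry, which silicon secures. The distant ketone and tertiary hydroxyl cannot reach the cationic centres through a favourable ring size; the hydroxyl is only silylated and is released in the methanolysis, and step 8 rehearses the same event on a simpler substrate.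

**Compound list**
1 | methyl acetoacetate | COC(=O)CC(C)=O | starting material
2 | geranyl bromide, (2E)-1-bromo-3,7-dimethylocta-2,6-diene | CC(C)=CCC/C(C)=C/CBr | starting material
3 | sodium lithium dianion of methyl acetoacetate | [Na+].[Li+].COC(=O)[CH-]C(=O)[CH2-] | intermediate
4 | methyl (6E)-7,11-dimethyl-3-oxododeca-6,10-dienoate | COC(=O)CC(=O)CC/C=C(\C)CCC=C(C)C | intermediate
5 | lithium (Z)-enolate of 4 | [Li+].COC(=O)/C=C(\[O-])CC/C=C(\C)CCC=C(C)C | intermediate
6 | methyl (2Z,6E)-7,11-dimethyl-3-(trifluoromethylsulfonyloxy)dodeca-2,6,10-trienoate | COC(=O)/C=C(/CC/C=C(\C)CCC=C(C)C)OS(=O)(=O)C(F)(F)F | intermediate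
7 | methyl (2Z,6S,7S,10S)-6,7:10,11-diepoxy-7,11-dimethyl-3-(trifluoromethylsulfonyloxy)dodec-2-enoate | COC(=O)/C=C(/CC[C@@H]1O[C@@]1(C)CC[C@@H]1OC1(C)C)OS(=O)(=O)C(F)(F)F | intermediate
8 | methyl (2Z,6S,7S,10S)-6,7:10,11-diepoxy-7,11-dimethyl-3-[(trimethylsilyl)methyl]dodec-2-enoate | COC(=O)/C=C(/CC[C@@H]1O[C@@]1(C)CC[C@@H]1OC1(C)C)C[Si](C)(C)C | intermediate
9 | (2Z,6S,7S,10S)-6,7:10,11-diepoxy-7,11-dimethyl-3-[(trimethylsilyl)methyl]dodec-2-en-1-ol | OC/C=C(/CC[C@@H]1O[C@@]1(C)CC[C@@H]1OC1(C)C)C[Si](C)(C)C | intermediate
10 | methanesulfonate of 9 | CS(=O)(=O)OC/C=C(/CC[C@@H]1O[C@@]1(C)CC[C@@H]1OC1(C)C)C[Si](C)(C)C | intermediate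
11 | (2Z,6S,7S,10S)-1-chloro-6,7:10,11-diepoxy-7,11-dimethyl-3-[(trimethylsilyl)methyl]dodec-2-ene | ClC/C=C(/CC[C@@H]1O[C@@]1(C)CC[C@@H]1OC1(C)C)C[Si](C)(C)C | intermediate
12 | [(2Z,6S,7S,10S)-6,7:10,11-diepoxy-7,11-dimethyl-3-[(trimethylsilyl)methyl]dodec-2-en-1-yl] phenyl sulfone | O=S(=O)(C/C=C(/CC[C@@H]1O[C@@]1(C)CC[C@@H]1OC1(C)C)C[Si](C)(C)C)c1ccccc1 | intermediate
13 | 3-O-trimethylsilyl ether of 14 | O=S(=O)(c1ccccc1)C[C@H]1[C@]2(C)CC[C@H](O[Si](C)(C)C)C(C)(C)O[C@H]2CCC1=C | intermediate
14 | (3S,5aS,6R,9aS)-2,2,5a-trimethyl-7-methylidene-6-[(phenylsulfonyl)methyl]decahydro-1-benzoxepin-3-ol (trans-fused, side chain equatorial) | O=S(=O)(c1ccccc1)C[C@H]1[C@]2(C)CC[C@H](O)C(C)(C)O[C@H]2CCC1=C | intermediate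
15 | spiro 1,2,4-trioxolane (ozonide) of 14 at the methylidene carbon | O=S(=O)(c1ccccc1)C[C@H]1[C@]2(C)CC[C@H](O)C(C)(C)O[C@H]2CCC13OCOO3 | intermediate
16 | (3S,5aS,6S,9aS)-3-hydroxy-2,2,5a-trimethyl-6-[(phenylsulfonyl)methyl]octahydro-1-benzoxepin-7(2H)-one | O=S(=O)(c1ccccc1)C[C@H]1[C@]2(C)CC[C@H](O)C(C)(C)O[C@H]2CCC1=O | intermediate
17 | (3S,5aS,6S,7R,9aS)-2,2,5a,7-tetramethyl-6-[(phenylsulfonyl)methyl]decahydro-1-benzoxepine-3,7-diol (7-OH axial) | O=S(=O)(c1ccccc1)C[C@H]1[C@]2(C)CC[C@H](O)C(C)(C)O[C@H]2CC[C@@]1(C)O | intermediate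
18 | trilithio derivative of 17 (both alkoxides and the α-sulfonyl carbanion) | [Li+].[Li+].[Li+].O=S(=O)(c1ccccc1)[CH-][C@H]1[C@]2(C)CC[C@H]([O-])C(C)(C)O[C@H]2CC[C@@]1(C)[O-] | intermediate
19 | (3S,5aS,6S,7R,9aS)-6-[(3Z,7S,8S,11S)-7,8:11,12-diepoxy-8,12-dimethyl-1-(phenylsulfonyl)-4-[(trimethylsilyl)methyl]tridec-3-en-1-yl]-2,2,5a,7-tetramethyldecahydro-1-benzoxepine-3,7-diol, both epimers at the sulfonyl carbon | C[Si](C)(C)C/C(CC[C@@H]1O[C@@]1(C)CC[C@@H]1OC1(C)C)=C\CC(S(=O)(=O)c1ccccc1)[C@H]1[C@]2(C)CC[C@H](O)C(C)(C)O[C@H]2CC[C@@]1(C)O | intermediate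
20 | (3S,5aS,6S,7R,9aS)-6-[(3Z,7S,8S,11S)-7,8:11,12-diepoxy-8,12-dimethyl-4-[(trimethylsilyl)methyl]tridec-3-en-1-yl]-2,2,5a,7-tetramethyldecahydro-1-benzoxepine-3,7-diol | C[Si](C)(C)C/C(CC[C@@H]1O[C@@]1(C)CC[C@@H]1OC1(C)C)=C\CC[C@H]1[C@]2(C)CC[C@H](O)C(C)(C)O[C@H]2CC[C@@]1(C)O | intermediate
21 | (5aS,6S,7R,9aS)-6-[(3Z,7S,8S,11S)-7,8:11,12-diepoxy-8,12-dimethyl-4-[(trimethylsilyl)methyl]tridec-3-en-1-yl]-7-hydroxy-2,2,5a,7-tetramethyloctahydro-1-benzoxepin-3(2H)-one | C[Si](C)(C)C/C(CC[C@@H]1O[C@@]1(C)CC[C@@H]1OC1(C)C)=C\CC[C@H]1[C@]2(C)CCC(=O)C(C)(C)O[C@H]2CC[C@@]1(C)O | intermediate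
22 | bis(trimethylsilyl) ether of 23 (ring A secondary and ring C tertiary oxygen) | C=C1CC[C@@H]2OC(C)(C)[C@@H](O[Si](C)(C)C)CC[C@@]2(C)[C@@H]1CC[C@H]1[C@]2(C)CCC(=O)C(C)(C)O[C@H]2CC[C@@]1(C)O[Si](C)(C)C | intermediate
23 | CNP0160418.1, (5aS,6S,7R,9aS)-7-hydroxy-6-{2-[(3S,5aS,6R,9aS)-3-hydroxy-2,2,5a-trimethyl-7-methylidenedecahydro-1-benzoxepin-6-yl]ethyl}-2,2,5a,7-tetramethyloctahydro-1-benzoxepin-3(2H)-one | C=C1CC[C@@H]2OC(C)(C)[C@@H](O)CC[C@@]2(C)[C@@H]1CC[C@H]1[C@]2(C)CCC(=O)C(C)(C)O[C@H]2CC[C@@]1(C)O | target

**Step count**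
Total step count: 14. Longest linear sequence: 14 steps (steps 1–14; chloride 11 from step 6 enters again in step 11).

**Steps most likely to fail**

Step 14. What may go wrong: the silyl triflate may be sequestered by the ketone (silyl enol ether formation, aldol-type capture of the allylsilane), or the epoxonium ion may be intercepted before the carbocycle closes. The fallback sets out from 20 and comes back at 22. The cascade is run at the alcohol oxidation level and the two secondary carbinols are told apart by the cascade itself. Diol 20 is acetylated only at its secondary hydroxyl (Ac2O, DMAP, pyridine, 0 °C) to give the ring D mono-acetate F1. Me3SiOTf and the hindered pyridine base at −78 °C then close rings A and B, with silylation of the new secondary and the tertiary oxygen, and a non-protic quench (Et3N) gives the tetracyclic acetate bis(trimethylsilyl) ether F2. i-Bu2AlH at −78 °C removes the acetate reductively to the ring D alcohol F3. Oxidation with Pr4N[RuO4] and N-methylmorpholine N-oxide gives 22, which is methanolysed to 23 as in step 14. Ring B is still the last ring to close.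

Step 11. What may go wrong: incomplete C-lithiation or aggregation of the trilithio species, so that slow C-alkylation lets O-alkylation or ionisation of the silicon-bearing allylic chloride (1,4-loss of silicon) take over. The fallback sets out from 17 and comes back at 20. Both hydroxyls are masked (Me3SiOTf, Et3N, CH2Cl2, −78 → 0 °C) to give the bis(trimethylsilyl) ether F4, which needs a single equivalent of n-BuLi. Alkylation of its monolithio derivative with 11 at −78 °C gives the alkylated sulfone F5. Na(Hg) in MeOH–THF followed by K2CO3 in MeOH removes the sulfonyl group and both silyl ethers and returns 20.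

Step 4. What may go wrong: opening or rearrangement of the trisubstituted epoxides by the Grignard reagent and its magnesium salts, or addition to the ester, during the cross-coupling. The fallback sets out from 6 and comes back at 8. Silicon is installed before the epoxides: Kumada coupling of triene triflate 6 (Pd(PPh3)4, Me3SiCH2MgCl) gives the triene allylsilane ester F6. Shi epoxidation with the L-fructose-derived ketone at pH 8 (NaHCO3, stoichiometric ketone) should then epoxidise only the two isolated trisubstituted alkenes, because the allylsilane alkene is deactivated by conjugation with the ester, and returns 8.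

**Further compounds**
F1 | step 14 | ring D 3-O-acetate of 20 | C[Si](C)(C)C/C(CC[C@@H]1O[C@@]1(C)CC[C@@H]1OC1(C)C)=C\CC[C@H]1[C@]2(C)CC[C@H](OC(C)=O)C(C)(C)O[C@H]2CC[C@@]1(C)O
F2 | step 14 | tetracyclic ring D acetate with trimethylsilyl ethers on the ring A secondary and ring C tertiary oxygen | C=C1CC[C@@H]2OC(C)(C)[C@@H](O[Si](C)(C)C)CC[C@@]2(C)[C@@H]1CC[C@H]1[C@]2(C)CC[C@H](OC(C)=O)C(C)(C)O[C@H]2CC[C@@]1(C)O[Si](C)(C)C
F3 | step 14 | tetracyclic ring D secondary alcohol with trimethylsilyl ethers on the ring A secondary and ring C tertiary oxygen | C=C1CC[C@@H]2OC(C)(C)[C@@H](O[Si](C)(C)C)CC[C@@]2(C)[C@@H]1CC[C@H]1[C@]2(C)CC[C@H](O)C(C)(C)O[C@H]2CC[C@@]1(C)O[Si](C)(C)C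
F4 | step 11 | 3,7-bis(trimethylsilyl) ether of 17 | O=S(=O)(c1ccccc1)C[C@H]1[C@]2(C)CC[C@H](O[Si](C)(C)C)C(C)(C)O[C@H]2CC[C@@]1(C)O[Si](C)(C)C
F5 | step 11 | 3,7-bis(trimethylsilyl) ether of 19, both epimers at the sulfonyl carbon | C[Si](C)(C)C/C(CC[C@@H]1O[C@@]1(C)CC[C@@H]1OC1(C)C)=C\CC(S(=O)(=O)c1ccccc1)[C@H]1[C@]2(C)CC[C@H](O[Si](C)(C)C)C(C)(C)O[C@H]2CC[C@@]1(C)O[Si](C)(C)C
F6 | step 4 | methyl (2Z,6E)-7,11-dimethyl-3-[(trimethylsilyl)methyl]dodeca-2,6,10-trienoate | COC(=O)/C=C(/CC/C=C(\C)CCC=C(C)C)C[Si](C)(C)C
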